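**Remark (assumption and numbering):** the target is taken as the (3S) enantiomer encoded in the SMILES, and geraniol is assumed to be geometrically pure (E). Chain atoms are C1–C8 from the ketone carbon (methyl groups on C3 and C7); ring A is C1'–C6' from the acyl-bearing carbon.

## Analysis of the target

Target 12 is an eight-carbon chain joined through its C1 ketone to C1' of a 1,2,4,5-tetrasubstituted benzene (ring A). In ring A, C2'–OH and C5'–OH are para to each other (a hydroquinone), C4' carries bromine para to the acyl carbon C1', and C3' and C6' carry hydrogen. The only stereocentre is C3 (S), a tertiary carbinol bearing OH, CH3 and two CH2 groups, so it must be set by discriminating methyl from methylene with no second centre to relay from. C3–OH is β to the C1 ketone: base can cause E1cB dehydration or retro-aldol cleavage of C2–C3, and the resulting enone would be trapped by C2'–OH as a racemic chromanone. The C3 and C7 tertiary alcohols ionise in strong acid, the hydroquinone is air-oxidisable, and the C4'–Br bond does not tolerate hydrogenolysis or halogen–metal exchange. The real difficulty is therefore protecting-group chemistry: the usual phenol ethers need BBr3, hydrogenolysis or strong acid for removal, all incompatible with the chain. The feature exploited here is that the para O/O pattern at C2'/C5', with the acyl group at C1' and bromine at C4', is the imprint of a 4-bromo-2-silyloxyfuran (its C2 and C5 become C2' and C5') joined across an alkyne (C1'–C6'). Ring A can thus be built last, onto a finished chain, with bromine delivered by the diene and no phenol protection.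

## Retrosynthetic reasoning

**12 ⇒ 11 ⇒ 10 ⇒ 7 + 9.** The ring bonds C1'–C2' and C5'–C6' are cut. They flank the C1'–C6' unit, which maps onto the alkyne of ynone 7, and their far ends are the two oxygen-bearing carbons, which map onto C2 and C5 of silyloxyfuran 9. This replaces a tetrasubstituted arene by an acyclic ynone and a five-membered diene. The forward reaction must be a regioselective [4+2] cycloaddition (furan C5 to the terminal alkyne carbon) giving oxanorbornadiene 10. Opening of the oxygen bridge must then aromatise 10 to silyl ether 11, whose single silyl group is removed to give 12.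

**9 ⇒ 8.** The O–Si bond is cut. Butenolide 8 already carries bromine on the carbon that becomes C4', so the forward step is only enolisation and O-silylation to the aromatic furan.

**7 ⇒ 6 ⇒ 5.** The bond between the carbonyl carbon (C1) and the alkyne is cut. A two-carbon alkynyl nucleophile adds to aldehyde 5 to give carbinol 6, which is oxidised to 7. The two alkyne carbons are the future C1' and C6'.

**5 ⇒ 4 ⇒ 3.** The oxidation level at C1 is lowered to the primary alcohol of triol 4, and the C7–O bond is cut by Markovnikov hydration of the one remaining alkene of diol 3. Both forward steps must leave the tertiary C3 carbinol untouched.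

**3 ⇒ 2 ⇒ 1.** The C2–H bond (regioselective reductive opening of epoxy alcohol 2 at C2) and the C3–O bond (reagent-controlled epoxidation of the allylic alcohol 1) are cut. The fixed (E) geometry of 1 turns the methyl/methylene problem at C3 into a choice of alkene face, which the hydroxyl-directed asymmetric epoxidation solves. Compound 1 supplies all ten chain carbons.

## Alternatives that were turned down

**Alternative 1:** Textbook disconnection of the C1–C1' bond in the polar sense. One of the two equivalent bromines of the symmetric bis(methoxymethyl) ether 1,4-dibromo-2,5-bis(methoxymethoxy)benzene A1 would undergo bromine–lithium exchange; addition to aldehyde 5 followed by oxidation would give the ketone (S)-1-[4-bromo-2,5-bis(methoxymethoxy)phenyl]-3,7-dihydroxy-3,7-dimethyloctan-1-one A2, and acid would remove the acetals. It was turned down for three reasons. Ring A is only purchased. The strongly basic aryllithium meets a β-alkoxide aldehyde prone to retro-aldol cleavage, or else two more silyl groups are needed. The final acidic deprotection acts on a β-hydroxy ketone flanked by two tertiary carbinols, so the protecting-group problem is moved to the last step rather than removed.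

**Alternative 2:** Aryne disconnection of C1–C1' and C2'–O together. The aryne 4-bromo-5-methoxybenzyne A4, generated with fluoride from 5-bromo-4-methoxy-2-(trimethylsilyl)phenyl trifluoromethanesulfonate A3, would insert into the C–O bond of (S)-3,7-dihydroxy-3,7-dimethyloctanoic acid A5 (carboxylate oxygen adds, the aryl anion attacks the carbonyl, the four-membered intermediate opens) to give (S)-1-(4-bromo-2-hydroxy-5-methoxyphenyl)-3,7-dihydroxy-3,7-dimethyloctan-1-one A6. It was turned down because the triple bond C1'≡C2' of A4 is flanked only by C3'–H and C6'–H, so no neighbouring group steers the addition. The remote groups pull in opposite directions: C5'–OMe (para to C2') favours oxygen attack at C2', whereas C4'–Br (para to C1') favours attack at C1', so a mixture of regioisomers is expected. In addition, A3 costs several steps, A6 still needs a demethylation the chain cannot survive, and hot fluoride invites retro-aldol loss from A5.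

**Alternative 3:** Biomimetic disconnection of the C3–O bond (conjugate hydration of a cymopolone-type enone). The enone (E)-1-[4-bromo-2,5-bis(methoxymethoxy)phenyl]-7-hydroxy-3,7-dimethyloct-2-en-1-one A7 would undergo copper-catalysed enantioselective conjugate borylation with a chiral bisphosphine and oxidation of the carbon–boron bond to give A2. It was turned down because the key step forms no carbon–carbon bond and simplifies nothing. Its selectivity depends on methyl/methylene discrimination at a β,β-dialkyl enone and on the geometric purity of A7, which isomerises easily, each isomer giving the opposite enantiomer. The phenols cannot be left free because the enone then closes to the racemic chromanone 7-bromo-6-hydroxy-2-(4-hydroxy-4-methylpentyl)-2-methylchroman-4-one A8, so the deprotection problem of alternative 1 returns.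

Key step: step 8

## Route

**Step 1**
Reactants: 1 geraniol, (E)-3,7-dimethylocta-2,6-dien-1-ol
Product: 2 (2S,3S)-2,3-epoxygeraniol, [(2S,3S)-3-methyl-3-(4-methylpent-3-en-1-yl)oxiran-2-yl]methanol
Conditions: Ti(OiPr)4 (5 mol%), L-(+)-diethyl tartrate (6 mol%), tBuOOH, 4 Å MS, CH2Cl2, −20 °C
Reagents that add atoms: tert-butyl hydroperoxide, CC(C)(C)OO
Why: Katsuki–Sharpless asymmetric epoxidation: the allylic hydroxyl binds the titanium tartrate, which delivers oxygen only to the 2,3-alkene and, with L-(+)-tartrate, to the face that gives (2S,3S), so C3 is set here; the isolated 6,7-alkene is not touched.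

**Step 2**
Reactants: 2 (2S,3S)-2,3-epoxygeraniol
Product: 3 (S)-3,7-dimethyloct-6-ene-1,3-diol
Conditions: NaAlH2(OCH2CH2OMe)2, THF, 0 °C → rt; aq. Rochelle salt work-up
Reagents that add atoms: none
Why: Regioselective reductive opening of a 2,3-epoxy alcohol: the aluminium alkoxide formed at O1 delivers hydride intramolecularly to C2, the less substituted epoxide carbon, giving the 1,3-diol. The C3–O bond is not broken, so the tertiary carbinol keeps its configuration, now described as (S).

**Step 3**
Reactants: 3 (S)-3,7-dimethyloct-6-ene-1,3-diol
Product: 4 (S)-3,7-dimethyloctane-1,3,7-triol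
Conditions: Co(acac)2 (cat.), PhSiH3, O2 (1 atm), THF, rt
Reagents that add atoms: dioxygen, O=O
Why: Mukaiyama hydration: a cobalt hydride transfers a hydrogen atom to C6, the tertiary C7 radical traps dioxygen and the peroxide is reduced by the silane to the Markovnikov tertiary alcohol. Free hydroxyls are tolerated and no stereocentre is formed or touched.

**Step 4**
Reactants: 4 (S)-3,7-dimethyloctane-1,3,7-triol
Product: 5 (S)-3,7-dihydroxy-3,7-dimethyloctanal
Conditions: TEMPO (10 mol%), PhI(OAc)2, CH2Cl2, rt; used without chromatography
Reagents that add atoms: none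
Why: Oxoammonium (TEMPO) oxidation acts only on the primary carbinol, since the two tertiary alcohols cannot be oxidised. The non-aqueous, near-neutral medium should stop at the aldehyde and avoid E1cB loss of the β-hydroxyl.

**Step 5**
Reactants: 5 (S)-3,7-dihydroxy-3,7-dimethyloctanal
Product: 6 (5S)-5,9-dimethyldec-1-yne-3,5,9-triol (both C3 epimers)
Conditions: HC≡CMgBr (3.5 equiv), THF, −78 → −20 °C; then pH 7 buffer
Reagents that add atoms: ethynylmagnesium bromide, C#C[Mg]Br
Why: Grignard 1,2-addition of an alkynyl nucleophile to an aldehyde; two equivalents are spent on the tertiary hydroxyls and the low temperature is meant to keep the magnesium β-alkoxide from retro-aldol cleavage. The new carbinol centre is formed without control, which is irrelevant because it is oxidised in step 6.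

**Step 6**
Reactants: 6 (5S)-5,9-dimethyldec-1-yne-3,5,9-triol
Product: 7 (S)-5,9-dihydroxy-5,9-dimethyldec-1-yn-3-one
Conditions: Dess–Martin periodinane, CH2Cl2, 0 °C; cold, rapid work-up
Reagents that add atoms: none
Why: Dess–Martin oxidation of the only oxidisable (secondary propargylic) alcohol gives the terminal ynone that serves as dienophile. Mild, metal-free conditions are chosen so that the C5 hydroxyl does not add to the ynone.

**Step 7**
Reactants: 8 4-bromofuran-2(5H)-one
Product: 9 4-bromo-2-(triisopropylsilyloxy)furan
Conditions: iPr3SiOTf, Et3N, CH2Cl2, 0 °C; pentane extraction, used directly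
Reagents that add atoms: triisopropylsilyl trifluoromethanesulfonate, CC(C)[Si](OS(=O)(=O)C(F)(F)F)(C(C)C)C(C)C
Why: Soft enolisation of the butenolide at C5 and O-silylation give the aromatic 2-silyloxyfuran with bromine retained at C4. The bulky triisopropylsilyl group is chosen for resistance to the free hydroxyls met in step 8.

**Step 8**
Reactants: 7 (S)-5,9-dihydroxy-5,9-dimethyldec-1-yn-3-one; 9 4-bromo-2-(triisopropylsilyloxy)furan
Product: 12 (S)-1-(4-bromo-2,5-dihydroxyphenyl)-3,7-dihydroxy-3,7-dimethyloctan-1-one, via oxanorbornadiene cycloadduct 10 (not isolated), via aryl silyl ether 11 (not isolated)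
Conditions: 9 (2 equiv), PhMe, rt → 60 °C, N2; then Et3N·3HF, THF, 0 °C → rt
Reagents that add atoms: none
Why: The step is a thermal Diels–Alder reaction of an electron-rich 2-silyloxyfuran with an acetylenic ketone followed by spontaneous aromatisation, the reaction type by which 2-silyloxy- and 2-alkoxyfurans give hydroquinone monoethers with acetylenic esters and ketones. The HOMO of 9 is largest at C5 (vinylogous to the silyloxy oxygen) and the LUMO of 7 is largest at the terminal alkyne carbon, so an asynchronous, intermolecular suprafacial [4+2] closure joins furan C5 to the terminal carbon (bond C5'–C6') and furan C2 to the acyl-bearing carbon (bond C1'–C2'), forming the six-membered carbocycle of ring A as the 7-oxabicyclo[2.2.1]heptadiene 10. In 10 the oxygen bridge ends on a ketal-type bridgehead; lone-pair assistance from the silyloxy oxygen breaks that C–O bond and loss of the proton at the other bridgehead aromatises the ring to 11, so the two furan oxygens become the para-related C2' and C5' oxygens. The selectivity the step needs is regiochemical (bromine para to the acyl group), and the substrate secures it electronically by the donor/acceptor polarisation just described and sterically because the unsubstituted alkyne terminus, not the acyl-bearing one, approaches the brominated end of the diene. The reverse orientation, which would put bromine at C3', is mismatched on both counts. No stereocentre of the product is created here (the two bridgehead centres of 10 disappear on aromatisation), and the C3 carbinol is remote from the reacting atoms and is carried through unchanged. Ring closure should be favoured over an open-chain Mukaiyama–Michael addition by the absence of a Lewis acid and by the non-polar solvent, and the excess of 9 covers any diene lost to the hydroxyl groups. Amine-buffered hydrogen fluoride then removes the one silyl group from 11 without the base that would trigger dehydration and chromanone formation.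

## Compound list

1 | geraniol, (E)-3,7-dimethylocta-2,6-dien-1-ol | CC(C)=CCC/C(C)=C/CO | starting material
2 | (2S,3S)-2,3-epoxygeraniol, [(2S,3S)-3-methyl-3-(4-methylpent-3-en-1-yl)oxiran-2-yl]methanol | OC[C@@H]1O[C@@]1(C)CCC=C(C)C | intermediate
3 | (S)-3,7-dimethyloct-6-ene-1,3-diol | OCC[C@@](C)(O)CCC=C(C)C | intermediate
4 | (S)-3,7-dimethyloctane-1,3,7-triol | OCC[C@@](C)(O)CCCC(C)(C)O | intermediate
5 | (S)-3,7-dihydroxy-3,7-dimethyloctanal | O=CC[C@@](C)(O)CCCC(C)(C)O | intermediate
6 | (5S)-5,9-dimethyldec-1-yne-3,5,9-triol (both C3 epimers) | C#CC(O)C[C@@](C)(O)CCCC(C)(C)O | intermediate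
7 | (S)-5,9-dihydroxy-5,9-dimethyldec-1-yn-3-one | C#CC(=O)C[C@@](C)(O)CCCC(C)(C)O | intermediate
8 | 4-bromofuran-2(5H)-one | O=C1OCC(Br)=C1 | starting material
9 | 4-bromo-2-(triisopropylsilyloxy)furan | CC(C)[Si](Oc1cc(Br)co1)(C(C)C)C(C)C | intermediate
10 | (3S)-1-[5-bromo-1-(triisopropylsilyloxy)-7-oxabicyclo[2.2.1]hepta-2,5-dien-2-yl]-3,7-dihydroxy-3,7-dimethyloctan-1-one (both bridgehead diastereomers) | CC(C)[Si](C(C)C)(C(C)C)OC12OC(C=C1C(=O)C[C@@](C)(O)CCCC(C)(C)O)C(Br)=C2 | intermediate (not isolated)
11 | (S)-1-[4-bromo-5-hydroxy-2-(triisopropylsilyloxy)phenyl]-3,7-dihydroxy-3,7-dimethyloctan-1-one | CC(C)[Si](C(C)C)(C(C)C)Oc1cc(Br)c(O)cc1C(=O)C[C@@](C)(O)CCCC(C)(C)O | intermediate (not isolated)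
12 | (S)-1-(4-bromo-2,5-dihydroxyphenyl)-3,7-dihydroxy-3,7-dimethyloctan-1-one | CC(C)(O)CCC[C@](C)(O)CC(=O)c1cc(O)c(Br)cc1O | target

## Step count and least certain steps

Total step count: 8. Longest linear sequence: 7 steps (steps 1–6 and 8); step 7 is a one-step side branch.

**Step 8 (key step).** Three things could go wrong. Carbon–carbon bond formation may stop after the first bond, giving open-chain conjugate addition of the silyloxyfuran instead of ring closure. The cycloaddition may be sluggish because bromine lowers the diene HOMO. Regiocontrol may erode if the steric and electronic preferences prove weaker than argued. The fallback sets out from 5 and comes back to the route at 12. Irradiation of 5 with 1,4-benzoquinone and a benzophenone sensitiser (Klinger–Kolvenbach photoacylation: hydrogen abstraction from the aldehyde, addition of the acyl radical to the quinone, tautomerisation) should give the bromine-free acylhydroquinone (S)-1-(2,5-dihydroxyphenyl)-3,7-dihydroxy-3,7-dimethyloctan-1-one F1. Monobromination of F1 with N-bromosuccinimide in acetonitrile at low temperature is expected to occur ortho to the unchelated C5'–OH on the side away from the acyl chain (C4'), by analogy with the bromination of gentisic esters, and would give 12.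

**Step 5.** The magnesium β-alkoxide of the aldehyde may fragment by retro-aldol cleavage, or 5 may dehydrate or oligomerise before the addition. The fallback sets out from 4 and comes back at 7, and step 6 is then not needed. Oxidation of the primary carbinol with TEMPO/NaOCl/NaClO2 gives (S)-3,7-dihydroxy-3,7-dimethyloctanoic acid F2, and carbodiimide coupling with N,O-dimethylhydroxylamine gives the Weinreb amide (S)-3,7-dihydroxy-N-methoxy-N,3,7-trimethyloctanamide F3. Its chelated tetrahedral adduct with excess ethynylmagnesium bromide cannot undergo retro-aldol cleavage and should release 7 on inverse acidic quench.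

**Step 6.** The C5 hydroxyl may add to the ynone (6-endo oxa-Michael cyclisation to a dihydropyranone), or the terminal ynone may oligomerise on concentration. The fallback sets out from 5 and comes back at 12, carrying both tertiary hydroxyls as silyl ethers:
- N-(trimethylsilyl)imidazole converts 5 into (S)-3,7-dimethyl-3,7-bis(trimethylsilyloxy)octanal F4.
- Ethynylmagnesium bromide gives (5S)-5,9-dimethyl-5,9-bis(trimethylsilyloxy)dec-1-yn-3-ol F5.
- Pyridine-buffered Dess–Martin oxidation gives (S)-5,9-dimethyl-5,9-bis(trimethylsilyloxy)dec-1-yn-3-one F6, which cannot cyclise.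
- Cycloaddition with 9 under the conditions of step 8 proceeds through (3S)-1-[5-bromo-1-(triisopropylsilyloxy)-7-oxabicyclo[2.2.1]hepta-2,5-dien-2-yl]-3,7-dimethyl-3,7-bis(trimethylsilyloxy)octan-1-one F7 to (S)-1-[4-bromo-5-hydroxy-2-(triisopropylsilyloxy)phenyl]-3,7-dimethyl-3,7-bis(trimethylsilyloxy)octan-1-one F8.
- Et3N·3HF removes all three silyl groups to give 12.

## Further compounds

F1 | step 8 | (S)-1-(2,5-dihydroxyphenyl)-3,7-dihydroxy-3,7-dimethyloctan-1-one | O=C(C[C@@](C)(O)CCCC(C)(C)O)c1cc(O)ccc1O
F2 | step 5 | (S)-3,7-dihydroxy-3,7-dimethyloctanoic acid | OC(=O)C[C@@](C)(O)CCCC(C)(C)O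
F3 | step 5 | (S)-3,7-dihydroxy-N-methoxy-N,3,7-trimethyloctanamide | CON(C)C(=O)C[C@@](C)(O)CCCC(C)(C)O
F4 | step 6 | (S)-3,7-dimethyl-3,7-bis(trimethylsilyloxy)octanal | O=CC[C@@](C)(O[Si](C)(C)C)CCCC(C)(C)O[Si](C)(C)C
F5 | step 6 | (5S)-5,9-dimethyl-5,9-bis(trimethylsilyloxy)dec-1-yn-3-ol | C#CC(O)C[C@@](C)(O[Si](C)(C)C)CCCC(C)(C)O[Si](C)(C)C
F6 | step 6 | (S)-5,9-dimethyl-5,9-bis(trimethylsilyloxy)dec-1-yn-3-one | C#CC(=O)C[C@@](C)(O[Si](C)(C)C)CCCC(C)(C)O[Si](C)(C)C
F7 | step 6 | (3S)-1-[5-bromo-1-(triisopropylsilyloxy)-7-oxabicyclo[2.2.1]hepta-2,5-dien-2-yl]-3,7-dimethyl-3,7-bis(trimethylsilyloxy)octan-1-one | CC(C)[Si](C(C)C)(C(C)C)OC12OC(C=C1C(=O)C[C@@](C)(O[Si](C)(C)C)CCCC(C)(C)O[Si](C)(C)C)C(Br)=C2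
F8 | step 6 | (S)-1-[4-bromo-5-hydroxy-2-(triisopropylsilyloxy)phenyl]-3,7-dimethyl-3,7-bis(trimethylsilyloxy)octan-1-one | CC(C)[Si](C(C)C)(C(C)C)Oc1cc(Br)c(O)cc1C(=O)C[C@@](C)(O[Si](C)(C)C)CCCC(C)(C)O[Si](C)(C)C
A1 | alternative 1 | 1,4-dibromo-2,5-bis(methoxymethoxy)benzene | COCOc1cc(Br)c(OCOC)cc1Br
A2 | alternative 1 | (S)-1-[4-bromo-2,5-bis(methoxymethoxy)phenyl]-3,7-dihydroxy-3,7-dimethyloctan-1-one | COCOc1cc(Br)c(OCOC)cc1C(=O)C[C@@](C)(O)CCCC(C)(C)O
A3 | alternative 2 | 5-bromo-4-methoxy-2-(trimethylsilyl)phenyl trifluoromethanesulfonate | COc1cc([Si](C)(C)C)c(OS(=O)(=O)C(F)(F)F)cc1Br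
A4 | alternative 2 | 4-bromo-5-methoxybenzyne | COC1=CC#CC=C1Br
A5 | alternative 2 | (S)-3,7-dihydroxy-3,7-dimethyloctanoic acid | OC(=O)C[C@@](C)(O)CCCC(C)(C)O
A6 | alternative 2 | (S)-1-(4-bromo-2-hydroxy-5-methoxyphenyl)-3,7-dihydroxy-3,7-dimethyloctan-1-one | COc1cc(C(=O)C[C@@](C)(O)CCCC(C)(C)O)c(O)cc1Br
A7 | alternative 3 | (E)-1-[4-bromo-2,5-bis(methoxymethoxy)phenyl]-7-hydroxy-3,7-dimethyloct-2-en-1-one | COCOc1cc(Br)c(OCOC)cc1C(=O)/C=C(\C)CCCC(C)(C)O
A8 | alternative 3 | 7-bromo-6-hydroxy-2-(4-hydroxy-4-methylpentyl)-2-methylchroman-4-one (racemic) | CC(C)(O)CCCC1(C)CC(=O)c2cc(O)c(Br)cc2O1
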